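The oxolane is disconnected between C2 (the ring carbon that carries the pentyl chain) and C3 (the carbinol carbon). The adjacent O1–C2 and C3–OH oxygens of the ring are the signature of a γ-alkoxyallyl metal adding to an aldehyde, so the key step is an intramolecular allylboration: an acyclic (Z)-γ-alkoxyallylboronate, tethered through the future ring oxygen to a masked aldehyde, closes the ring on unmasking, forms the C2–C3 bond and sets both new stereocentres (2,3-cis, 2,5-trans) in one operation. The vinyl group left on C2 is then extended to pentyl, and the unsaturated side chain and the myristate are added last, after the only hydrogenation.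

Key step: step 5

Step 1
Reactants: 1 (2R)-2-[(benzyloxy)methyl]oxirane
Product: 2 (2R)-1-(benzyloxy)pent-4-en-2-ol
Conditions: vinylmagnesium bromide, CuBr·SMe2 (10 mol %), THF, −40 to −20 °C; aq. NH4Cl
Reagents that add atoms: vinylmagnesium bromide, C=C[Mg]Br
Why: Copper-catalysed Grignard opening of the terminal epoxide (SN2 at the CH2 carbon) should give the homoallylic alcohol with the purchased stereocentre, the future C5 of the oxolane, untouched.

Step 2
Reactants: 2 (2R)-1-(benzyloxy)pent-4-en-2-ol
Product: 4 (2R)-1-(benzyloxy)-4,4-dimethoxybutan-2-ol, via hydroxy aldehyde 3 (not isolated)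
Conditions: O3, CH2Cl2–MeOH, −78 °C; Me2S; then p-TsOH (cat.), MeOH, rt
Reagents that add atoms: methanol, CO
Why: Ozonolysis with reductive work-up cleaves the only alkene, and acid-catalysed acetalisation in the same pot should mask aldehyde 3 as a dimethyl acetal that survives the strong base of step 4; the carbinol centre is not involved.

Step 3
Reactants: 4 (2R)-1-(benzyloxy)-4,4-dimethoxybutan-2-ol
Product: 5 ({[(2R)-4,4-dimethoxy-2-(prop-2-en-1-yloxy)butyl]oxy}methyl)benzene
Conditions: NaH, allyl bromide, n-Bu4NI (cat.), THF–DMF, 0 °C to rt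
Reagents that add atoms: allyl bromide, C=CCBr
Why: Williamson ether synthesis on the secondary alkoxide should install the allyl ether whose O–CH2 carbon becomes C2 of the oxolane; acetal and benzyl ether are stable to base.

Step 4
Reactants: 5 ({[(2R)-4,4-dimethoxy-2-(prop-2-en-1-yloxy)butyl]oxy}methyl)benzene
Product: 7 2-[(2Z)-3-{[(2R)-1-(benzyloxy)-4,4-dimethoxybutan-2-yl]oxy}prop-2-en-1-yl]-4,4,5,5-tetramethyl-1,3,2-dioxaborolane, via lithiated allyl ether 6 (not isolated)
Conditions: s-BuLi, THF, −78 °C; then 2-isopropoxy-4,4,5,5-tetramethyl-1,3,2-dioxaborolane, −78 °C to rt; aq. NH4Cl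
Reagents that add atoms: 2-isopropoxy-4,4,5,5-tetramethyl-1,3,2-dioxaborolane, CC(C)OB1OC(C)(C)C(C)(C)O1
Why: α-Lithiation of the allyl ether gives the oxygen-chelated 1-alkoxyallyllithium, and borylation at its γ-carbon (lithiation–borylation) should give the (Z)-γ-alkoxyallylboronate, the Z geometry following from the internal O–Li chelate.

Step 5
Reactants: 7 2-[(2Z)-3-{[(2R)-1-(benzyloxy)-4,4-dimethoxybutan-2-yl]oxy}prop-2-en-1-yl]-4,4,5,5-tetramethyl-1,3,2-dioxaborolane
Product: 10 (2S,3S,5R)-5-[(benzyloxy)methyl]-2-ethenyloxolan-3-ol, via aldehyde 8 (not isolated), via borate ester 9 (not isolated)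
Conditions: Yb(OTf)3 (10 mol %), MeCN–H2O (9:1), 0.01 M, 40 °C; then aq. NaHCO3
Reagents that add atoms: water, O
Why: Mild Lewis-acid hydrolysis of the dimethyl acetal releases aldehyde 8, whose carbonyl oxygen binds boron while the γ-carbon of the allylboronate attacks the carbonyl carbon through a closed six-membered chair transition state with allylic transposition, giving borate ester 9 and, after hydrolysis, alcohol 10. The closest known reaction type is the intramolecular allylboration of ω-formyl allylboronates, in particular the cyclisation of γ-(ω-formylalkoxy)allylboronates to 2-vinyl cyclic ether 3-ols. The oxolane is closed by formation of its C2–C3 bond in a 5-exo mode with respect to both the carbonyl group and the enol ether double bond, which ends as the exocyclic vinyl group. The Z geometry of the enol ether places the ring oxygen axial on the chair, so the chair is cis-fused to the forming five-membered ring and the C2 vinyl and C3 hydroxyl should come out cis (syn adduct). The existing stereocentre (C5 of the oxolane) controls the face, because its CH2OBn group prefers the convex side of this bicyclic transition state, away from the axial C–O–B bond, which makes it trans to both new substituents. The step needs acetal cleavage without hydrolysis of the enol ether boronate and ring closure faster than intermolecular allylation; the first is secured by the neutral aqueous lanthanide catalyst and the second by high dilution and the short tether.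

Step 6
Reactants: 10 (2S,3S,5R)-5-[(benzyloxy)methyl]-2-ethenyloxolan-3-ol
Product: 11 (2S,3S,5R)-5-[(benzyloxy)methyl]-2-[(1E)-pent-1-en-1-yl]oxolan-3-ol
Conditions: pent-1-ene (10 equiv), second-generation Hoveyda–Grubbs catalyst (5 mol %), CH2Cl2, 40 °C, sealed tube
Reagents that add atoms: pent-1-ene, C=CCCC
Why: Olefin cross-metathesis of the only alkene with an excess of a simple terminal alkene should extend the C2 substituent to five carbons; the alkene geometry is immaterial because step 8 saturates it.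

Step 7
Reactants: 11 (2S,3S,5R)-5-[(benzyloxy)methyl]-2-[(1E)-pent-1-en-1-yl]oxolan-3-ol
Product: 12 tert-butyl({(2S,3S,5R)-5-[(benzyloxy)methyl]-2-[(1E)-pent-1-en-1-yl]oxolan-3-yl}oxy)dimethylsilane
Conditions: TBSCl, imidazole, DMF, rt
Reagents that add atoms: tert-butyldimethylsilyl chloride, CC(C)(C)[Si](C)(C)Cl
Why: Standard silyl protection of the ring hydroxyl, so that the later oxidation and acylation address only the side-chain oxygen.

Step 8
Reactants: 12 tert-butyl({(2S,3S,5R)-5-[(benzyloxy)methyl]-2-[(1E)-pent-1-en-1-yl]oxolan-3-yl}oxy)dimethylsilane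
Product: 13 [(2R,4S,5S)-4-{[tert-butyl(dimethyl)silyl]oxy}-5-pentyloxolan-2-yl]methanol
Conditions: H2 (1 atm), Pd/C (10 %), EtOAc, rt
Reagents that add atoms: none
Why: Catalytic hydrogenation should saturate the pentenyl group to pentyl and hydrogenolyse the benzyl ether in one operation, at a stage where no alkene that must survive is present.

Step 9
Reactants: 13 [(2R,4S,5S)-4-{[tert-butyl(dimethyl)silyl]oxy}-5-pentyloxolan-2-yl]methanol
Product: 14 (2R,4S,5S)-4-{[tert-butyl(dimethyl)silyl]oxy}-5-pentyloxolane-2-carbaldehyde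
Conditions: Dess–Martin periodinane, NaHCO3, CH2Cl2, 0 °C to rt
Reagents that add atoms: none
Why: Dess–Martin oxidation of the primary alcohol under buffered conditions should give the α-alkoxy aldehyde without epimerisation; it is used without storage.

Step 10
Reactants: 14 (2R,4S,5S)-4-{[tert-butyl(dimethyl)silyl]oxy}-5-pentyloxolane-2-carbaldehyde and 15 9-bromonon-1-ene
Product: 17 (1R)-1-[(2R,4S,5S)-4-{[tert-butyl(dimethyl)silyl]oxy}-5-pentyloxolan-2-yl]dec-9-en-1-ol, via non-8-enylmagnesium bromide 16 (not isolated)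
Conditions: 15, Mg, Et2O, rt; then added to 14 and MgBr2·OEt2 in CH2Cl2, −78 °C; aq. NH4Cl
Reagents that add atoms: none
Why: Chelation-controlled Grignard addition: magnesium bridges the aldehyde oxygen and the ring oxygen, and the alkyl group should add to the exposed face of the chelate to give the threo (syn) carbinol, which is the (1R) centre.

Step 11
Reactants: 17 (1R)-1-[(2R,4S,5S)-4-{[tert-butyl(dimethyl)silyl]oxy}-5-pentyloxolan-2-yl]dec-9-en-1-ol
Product: 18 (1R)-1-[(2R,4S,5S)-4-{[tert-butyl(dimethyl)silyl]oxy}-5-pentyloxolan-2-yl]dec-9-en-1-yl tetradecanoate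
Conditions: tetradecanoyl chloride, pyridine, DMAP (cat.), CH2Cl2, 0 °C to rt
Reagents that add atoms: tetradecanoyl chloride, CCCCCCCCCCCCCC(=O)Cl
Why: DMAP-catalysed acylation of the only free hydroxyl should install the myristate with retention at the carbinol carbon.

Step 12
Reactants: 18 (1R)-1-[(2R,4S,5S)-4-{[tert-butyl(dimethyl)silyl]oxy}-5-pentyloxolan-2-yl]dec-9-en-1-yl tetradecanoate
Product: 19 (1R)-1-[(2R,4S,5S)-4-hydroxy-5-pentyloxolan-2-yl]dec-9-en-1-yl tetradecanoate
Conditions: HF·pyridine, pyridine, THF, 0 °C to rt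
Reagents that add atoms: none
Why: Fluoride desilylation under buffered conditions should free the ring hydroxyl and leave ester and terminal alkene intact; acyl migration is not expected because ester and hydroxyl lie on opposite faces of the ring.

Compound list
1 | (2R)-2-[(benzyloxy)methyl]oxirane ((R)-benzyl glycidyl ether) | c1ccccc1COC[C@H]1CO1 | starting material
2 | (2R)-1-(benzyloxy)pent-4-en-2-ol | c1ccccc1COC[C@H](O)CC=C | intermediate
3 | (3R)-4-(benzyloxy)-3-hydroxybutanal | c1ccccc1COC[C@H](O)CC=O | intermediate (not isolated)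
4 | (2R)-1-(benzyloxy)-4,4-dimethoxybutan-2-ol | c1ccccc1COC[C@H](O)CC(OC)OC | intermediate
5 | ({[(2R)-4,4-dimethoxy-2-(prop-2-en-1-yloxy)butyl]oxy}methyl)benzene | c1ccccc1COC[C@H](OCC=C)CC(OC)OC | intermediate
6 | 1-lithio derivative of 5 at the allylic O–CH carbon (oxygen-chelated 1-alkoxyallyllithium) | c1ccccc1COC[C@H](OC([Li])C=C)CC(OC)OC | intermediate (not isolated)
7 | 2-[(2Z)-3-{[(2R)-1-(benzyloxy)-4,4-dimethoxybutan-2-yl]oxy}prop-2-en-1-yl]-4,4,5,5-tetramethyl-1,3,2-dioxaborolane | c1ccccc1COC[C@H](O/C=C\CB2OC(C)(C)C(C)(C)O2)CC(OC)OC | intermediate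
8 | (3R)-4-(benzyloxy)-3-{[(1Z)-3-(4,4,5,5-tetramethyl-1,3,2-dioxaborolan-2-yl)prop-1-en-1-yl]oxy}butanal | c1ccccc1COC[C@H](O/C=C\CB2OC(C)(C)C(C)(C)O2)CC=O | intermediate (not isolated)
9 | 2-{[(2S,3S,5R)-5-[(benzyloxy)methyl]-2-ethenyloxolan-3-yl]oxy}-4,4,5,5-tetramethyl-1,3,2-dioxaborolane | c1ccccc1COC[C@H]1C[C@H](OB2OC(C)(C)C(C)(C)O2)[C@H](C=C)O1 | intermediate (not isolated)
10 | (2S,3S,5R)-5-[(benzyloxy)methyl]-2-ethenyloxolan-3-ol | c1ccccc1COC[C@H]1C[C@H](O)[C@H](C=C)O1 | intermediate
11 | (2S,3S,5R)-5-[(benzyloxy)methyl]-2-[(1E)-pent-1-en-1-yl]oxolan-3-ol | c1ccccc1COC[C@H]1C[C@H](O)[C@H](/C=C/CCC)O1 | intermediate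
12 | tert-butyl({(2S,3S,5R)-5-[(benzyloxy)methyl]-2-[(1E)-pent-1-en-1-yl]oxolan-3-yl}oxy)dimethylsilane | c1ccccc1COC[C@H]1C[C@H](O[Si](C)(C)C(C)(C)C)[C@H](/C=C/CCC)O1 | intermediate
13 | [(2R,4S,5S)-4-{[tert-butyl(dimethyl)silyl]oxy}-5-pentyloxolan-2-yl]methanol | OC[C@H]1C[C@H](O[Si](C)(C)C(C)(C)C)[C@H](CCCCC)O1 | intermediate
14 | (2R,4S,5S)-4-{[tert-butyl(dimethyl)silyl]oxy}-5-pentyloxolane-2-carbaldehyde | O=C[C@H]1C[C@H](O[Si](C)(C)C(C)(C)C)[C@H](CCCCC)O1 | intermediate
15 | 9-bromonon-1-ene | C=CCCCCCCCBr | starting material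
16 | non-8-enylmagnesium bromide | C=CCCCCCCC[Mg]Br | intermediate (not isolated)
17 | (1R)-1-[(2R,4S,5S)-4-{[tert-butyl(dimethyl)silyl]oxy}-5-pentyloxolan-2-yl]dec-9-en-1-ol | C=CCCCCCCC[C@@H](O)[C@H]1C[C@H](O[Si](C)(C)C(C)(C)C)[C@H](CCCCC)O1 | intermediate
18 | (1R)-1-[(2R,4S,5S)-4-{[tert-butyl(dimethyl)silyl]oxy}-5-pentyloxolan-2-yl]dec-9-en-1-yl tetradecanoate | C=CCCCCCCC[C@@H](OC(=O)CCCCCCCCCCCCC)[C@H]1C[C@H](O[Si](C)(C)C(C)(C)C)[C@H](CCCCC)O1 | intermediate
19 | (1R)-1-[(2R,4S,5S)-4-hydroxy-5-pentyloxolan-2-yl]dec-9-en-1-yl tetradecanoate | C=CCCCCCCC[C@@H](OC(=O)CCCCCCCCCCCCC)[C@H]1C[C@H](O)[C@H](CCCCC)O1 | target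

Total step count: 12. Longest linear sequence: 12 steps (steps 1 to 12 from compound 1; compound 15 enters in step 10 as its Grignard reagent).

Steps most likely to fail

Step 5. The enol ether boronate may be hydrolysed or protodeboronated while the acetal is cleaved, the oxocarbenium ion may be allylated directly before hydrolysis through an open transition state, or intermolecular allylation may compete with ring closure. The fallback separates unmasking from ring closure by changing the metal. It sets out from 5: lithiation as in step 4 and quenching with Bu3SnCl should give tributyl[(2Z)-3-{[(2R)-1-(benzyloxy)-4,4-dimethoxybutan-2-yl]oxy}prop-2-en-1-yl]stannane F1. Acetal hydrolysis with pyridinium p-toluenesulfonate in acetone–H2O should give (3R)-4-(benzyloxy)-3-{[(1Z)-3-(tributylstannyl)prop-1-en-1-yl]oxy}butanal F2, which does not cyclise at room temperature and can be purified. Heating F2 in toluene at 100 °C should close the ring thermally through the same closed transition state, with tin in place of boron, and the route is rejoined at 10.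

Step 10. Chelation may be incomplete, so that facial selectivity at the new carbinol centre is poor, and the Grignard reagent may also enolise or reduce the aldehyde. The fallback sets the centre by reduction instead of addition. It sets out from 14: addition of 16 without additive should give 17 together with its epimer (1S)-1-[(2R,4S,5S)-4-{[tert-butyl(dimethyl)silyl]oxy}-5-pentyloxolan-2-yl]dec-9-en-1-ol F3. Dess–Martin oxidation of the mixture should give 1-[(2R,4S,5S)-4-{[tert-butyl(dimethyl)silyl]oxy}-5-pentyloxolan-2-yl]dec-9-en-1-one F4. Reduction with LiBH(s-Bu)3 in THF at −78 °C, under non-chelation control with hydride delivered anti to the ring C–O bond, should give the threo alcohol, and the route is rejoined at 17.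

Step 6. Cross-metathesis may be slow at a vinyl group flanked by the ring oxygen and the cis hydroxyl, with homodimerisation of pent-1-ene and alkene isomerisation taking over. The fallback builds the chain by cross-coupling. It sets out from 10: silylation as in step 7 should give tert-butyl({(2S,3S,5R)-5-[(benzyloxy)methyl]-2-ethenyloxolan-3-yl}oxy)dimethylsilane F5. Hydroboration with 9-BBN in THF should give 9-{2-[(2S,3S,5R)-5-[(benzyloxy)methyl]-3-{[tert-butyl(dimethyl)silyl]oxy}oxolan-2-yl]ethyl}-9-borabicyclo[3.3.1]nonane F6. B-alkyl Suzuki–Miyaura coupling of F6 with (E)-1-bromoprop-1-ene (Pd(dppf)Cl2, K3PO4, DMF–H2O) should give tert-butyl({(2S,3S,5R)-5-[(benzyloxy)methyl]-2-[(3E)-pent-3-en-1-yl]oxolan-3-yl}oxy)dimethylsilane F7. Hydrogenation of F7 under the conditions of step 8 rejoins the route at 13.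

Further compounds
F1 | step 5 | tributyl[(2Z)-3-{[(2R)-1-(benzyloxy)-4,4-dimethoxybutan-2-yl]oxy}prop-2-en-1-yl]stannane | c1ccccc1COC[C@H](O/C=C\C[Sn](CCCC)(CCCC)CCCC)CC(OC)OC
F2 | step 5 | (3R)-4-(benzyloxy)-3-{[(1Z)-3-(tributylstannyl)prop-1-en-1-yl]oxy}butanal | c1ccccc1COC[C@H](O/C=C\C[Sn](CCCC)(CCCC)CCCC)CC=O
F3 | step 10 | (1S)-1-[(2R,4S,5S)-4-{[tert-butyl(dimethyl)silyl]oxy}-5-pentyloxolan-2-yl]dec-9-en-1-ol | C=CCCCCCCC[C@H](O)[C@H]1C[C@H](O[Si](C)(C)C(C)(C)C)[C@H](CCCCC)O1
F4 | step 10 | 1-[(2R,4S,5S)-4-{[tert-butyl(dimethyl)silyl]oxy}-5-pentyloxolan-2-yl]dec-9-en-1-one | C=CCCCCCCCC(=O)[C@H]1C[C@H](O[Si](C)(C)C(C)(C)C)[C@H](CCCCC)O1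
F5 | step 6 | tert-butyl({(2S,3S,5R)-5-[(benzyloxy)methyl]-2-ethenyloxolan-3-yl}oxy)dimethylsilane | c1ccccc1COC[C@H]1C[C@H](O[Si](C)(C)C(C)(C)C)[C@H](C=C)O1
F6 | step 6 | 9-{2-[(2S,3S,5R)-5-[(benzyloxy)methyl]-3-{[tert-butyl(dimethyl)silyl]oxy}oxolan-2-yl]ethyl}-9-borabicyclo[3.3.1]nonane | c1ccccc1COC[C@H]1C[C@H](O[Si](C)(C)C(C)(C)C)[C@H](CCB2C3CCCC2CCC3)O1
F7 | step 6 | tert-butyl({(2S,3S,5R)-5-[(benzyloxy)methyl]-2-[(3E)-pent-3-en-1-yl]oxolan-3-yl}oxy)dimethylsilane | c1ccccc1COC[C@H]1C[C@H](O[Si](C)(C)C(C)(C)C)[C@H](CC/C=C/C)O1
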